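## The problem

Garcinisidone E (17) is a depsidone: ring A (the benzoate ring) and ring B are joined twice, by a diaryl ether oxygen and by an aryl ester, so that a seven-membered dioxepinone lies between them. Depsidone numbering is used throughout: C11 lactone carbonyl, O10 ester oxygen, O5 ether oxygen, ring A C1 to C4, ring B C6 to C9. Ring A carries hydroxyls on C1 and C3 and 3-methylbut-2-enyl groups on C2 and C4, so it is fully substituted. Ring B carries a hydroxyl on C7 and a 2,2-dimethyl-2H-pyran fused through its oxygen to C8 and through its vinyl carbon to C9, which gives ring B four oxygens in a 1,2,4,5 pattern. There is no stereocentre, so the task is purely regiochemical: the ring B oxygens must be told apart as ether, ester and free phenol, the pyran must sit on the right edge, and two C5 chains must end on C2 and C4 and not on C6 or on oxygen. The groups that will not survive rough treatment are the prenyl olefins (they close onto the neighbouring phenols to chromans under acid), the chromene olefin (acid, electrophilic oxidants), the aryl ester (hydroxide, alkoxide) and any hydroquinone intermediate (air). The oxygen pattern of ring B is that of a hydroxy-para-quinone, which allows its oxygens to be differentiated by oxidation level. The feature that makes the key step possible lies in ring A: in the bare core C2 and C4 are its only unsubstituted carbons, C2 is ortho to O1 and O3, and C4 is ortho to O3 and para to O1, so an allyl group leaving either oxygen by a sigmatropic shift can only come to rest on C2 or C4.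

## Retrosynthesis

**Side-chain olefins and silyl group (17 from 16 from 15).** The O7–Si bond is cut first, then the two trisubstituted C=C bonds, so that 17 goes back to silyl ether 16 and then to the 2,4-diallyl compound 15. Cutting inside the side chains is preferred to cutting the aryl–CH2 bonds of intact prenyl groups, because every direct prenylation of C2 and C4 is ambiguous. Base-mediated C-prenylation competes with O-alkylation, prenyl ethers rearrange to the 1,1-dimethylallyl isomer, and 1,1-dimethylallyl ethers give prenyl only when the shift stops at the ortho carbon. Compound 15 is simpler in that its side chains are terminal, acid-stable olefins. The forward steps must engage only monosubstituted olefins (the chromene olefin is cyclic, conjugated and next to a quaternary carbon) and must free O7 without acid.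

**Ring A carbon–carbon bonds (15 from 13).** The C2–CH2 and C4–CH2 bonds are cut together, which leads to the bis(allyl ether) 13 and moves both carbon chains onto O1 and O3. Against a bromination and cross-coupling sequence this costs no extra functional group; against Friedel–Crafts alkylation it is free of O- versus C-selectivity and of acid. Compound 13 has no carbon substituent on ring A and can be assembled from a symmetrical phloroglucinol unit. The forward reaction must move both groups, must leave ring B alone and must tolerate the chromene and the lactone at about 195 °C. For that reason O7 carries a silyl group and not a third allyl group, which would rearrange to C6.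

**Silyl ether and lactone (13 from 12 from 10).** Removing the silyl group gives phenol 12. Cutting the acyl C11–O10 bond of 12 gives a hydroxy acid, which is written one oxidation level higher as the aryloxyquinone acid 10. The ester is cut before the ether because the reverse order needs a copper-mediated ring closure of a hindered depside. With the ether in place, reduction of the quinone sets free exactly one hydroxyl that can reach the carboxyl group, and the other one becomes the C7 phenol. A free acid is chosen over a methyl ester because closing an aryl ester from a methyl ester is uphill against methanol, whereas carbodiimide closure of the acid is the standard depsidone ring closure.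

**Diaryl ether and carboxyl oxidation level (10 from 9 from 3 and 8).** Acid 10 goes back to aldehyde 9. Cutting the bond between the ether oxygen and the quinone carbon of 9 gives the phenol 3 and the chloroquinone 8. This cut places the electrophile on ring B, where the chlorine sits on the quinone carbon that is electronically preferred for conjugate attack, and it leaves ring A as a plain phenoxide. The formyl group is used as carboxyl precursor because it tolerates the coupling and is raised to the acid under buffered conditions.

**Pyran ring and chloride (8 from 7 from 4 and 5).** Chloride 8 comes from the vinylogous acid 7. Cutting the pyran of 7 at its O–CMe2 bond and at the bond from the ring to the vinyl carbon gives 2,5-dihydroxy-1,4-benzoquinone 4 and 3-methylbut-2-enal 5. Either mode of ring closure on the symmetrical quinone gives the same compound, so the annulation needs only to be stopped after one pyran.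

**Allyl ethers (3 from 1 and 2).** Both O-allyl bonds of 3 are cut to give 2,4,6-trihydroxybenzaldehyde 1 and allyl bromide 2. The third hydroxyl is held back by its hydrogen bond to the formyl group, so both migrating groups are installed in one operation and no later selective protection of ring A is needed.

## Roads not taken

**Alternative 1:** The cut goes through the pyran of ring B and makes its formation the centre of the plan. An amine salt condenses 5 with a quinone CH of 4 and the oxatriene closes by 6π electrocyclization to 6-hydroxy-2,2-dimethyl-2H-chromene-5,8-dione A1.
- Merits: two cheap achiral materials, the whole oxygen pattern of ring B and the chromene in one step, and no regiochemical ambiguity.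
- Weak points: as a strategy it answers only the ring B half of the problem and is silent on how C2 and C4 receive their chains. Its natural complement is a ring A partner that already carries both chains, such as methyl 2,4,6-trihydroxy-3,5-bis(3-methylbut-2-enyl)benzoate A2. C-prenylation to reach A2 is poorly selective, its three hydroxyls would have to be told apart in the ether formation, and its olefins would have to pass through oxidation and lactonization.
- Comparison: this reaction is not a rival but part of the chosen route, since A1 is compound 7 and step 2 makes it. With A2 the endgame would be up to four steps shorter (no silylation, rearrangement, metathesis or desilylation). The chosen plan sets against this that both ring A carbon–carbon bonds are formed at defined positions by intramolecular delivery and that the acid-sensitive olefins appear only in the last two steps.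

**Alternative 2:** The ester oxygen is removed retrosynthetically, so the depsidone goes back to a xanthone. CF3CO3H adds to the ketone of the chroman-fused diacetoxy benzyloxy xanthone A4, and migration of the ring B aryl carbon from carbon to oxygen gives the chroman-fused diacetoxy benzyloxy depsidone A3.
- Merits: xanthones are made in one condensation of a salicylic acid with a phenol, and one oxygen insertion would create the seven-membered ring and the ester. If it worked, the core would be reached in fewer steps than the four (steps 3 to 6) the chosen plan spends on it.
- Weak points: a xanthone carbonyl is flanked by two donor-substituted aryl rings and is a poor acceptor for peracid. The choice between two aryl migrating groups has to be engineered with acetates. The peracid excludes the chromene and any side-chain olefin, so the pyran must travel as a chroman and be dehydrogenated later, and the benzyl group must be removed before any olefin is present. Ring A still lacks its chains, so the rearrangement and metathesis endgame would be needed anyway.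
- Comparison: bolder and potentially shorter to the core, but longer and less certain overall. The chosen plan carries the chromene from step 2 and forms each carbon–oxygen bond where electronics dictate it.

**Alternative 3:** Ring A is cut at the two carbon–carbon bonds that flank its ether-bearing and acyl-bearing carbons. The 2,4-diprenyl 1-methoxy-1,3-bis(trimethylsilyloxy)diene A6 adds to the ring B aryloxypropiolate A7, and loss of methanol aromatizes the adduct to the fully substituted benzoate A5.
- Merits: ring A is created with both prenyl groups and both hydroxyls in place, the regiochemistry follows from the polarization of the two partners, and no late carbon–carbon bond formation is needed. In convergence it is better than the chosen plan.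
- Weak points: A6 is substituted at its reacting terminus, which slows the cycloaddition, and it needs a doubly alkylated acetoacetate as precursor. A7 is an ynol ether ester of uncertain accessibility and stability. After A5 the methoxymethyl groups must be removed with acid in the presence of ortho-prenyl phenols and the chromene, and the lactone must be closed from a methyl ester.
- Comparison: the chosen plan sets against the higher convergence its simple commercial fragments, known reaction types at every step and the late appearance of the acid-labile olefins.

Key step: step 8

Remark on the chemistry: "pyranodepsidone" below means 11H-dibenzo[b,e][1,4]dioxepin-11-one with a 2,2-dimethyl-2H-pyran fused to ring B (pyran oxygen on C8, pyran C4 on C9). Hydroxyquinone 7 is written as its para-quinone tautomer, and its ortho-quinone tautomer is the same compound in equilibrium.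

## Route

Step 1
Reactants: 1 2,4,6-trihydroxybenzaldehyde; 2 allyl bromide
Product: 3 2,4-bis(allyloxy)-6-hydroxybenzaldehyde
Conditions: 2 (2.1 equiv), K2CO3 (2.2 equiv), DMF, 0 °C to rt
Reagents that add atoms: none
Why: Williamson O-allylation; the para hydroxyl and one ortho hydroxyl react, while the last ortho hydroxyl stays locked in a hydrogen bond to the formyl group, so the reaction should stop at the bis-ether. Carbonate in a polar aprotic solvent favours O- over C-allylation of the phloroglucinol ring.

Step 2
Reactants: 4 2,5-dihydroxy-1,4-benzoquinone; 5 3-methylbut-2-enal
Product: 7 6-hydroxy-2,2-dimethyl-2H-chromene-5,8-dione, via Knoevenagel oxatriene 6 (not isolated)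
Conditions: ethylenediammonium diacetate (10 mol %), 1,4-dioxane, 80 °C; 5 added slowly to 4 (1.5 equiv)
Reagents that add atoms: none
Why: Domino Knoevenagel condensation and 6π-oxa-electrocyclization (formal [3+3] annulation of a vinylogous acid with an enal): the iminium ion of 5 condenses at the enolic CH of 4 and oxatriene 6 closes to the 2H-pyran. Closure through either flanking oxygen gives the same compound after tautomerization, and the excess of 4 with slow addition of 5 should hold back a second annulation.

Step 3
Reactants: 7 6-hydroxy-2,2-dimethyl-2H-chromene-5,8-dione
Product: 8 6-chloro-2,2-dimethyl-2H-chromene-5,8-dione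
Conditions: (COCl)2, DMF (cat.), CH2Cl2, 0 °C to rt
Reagents that add atoms: oxalyl chloride, O=C(Cl)C(Cl)=O
Why: Conversion of a vinylogous acid into its vinylogous acid chloride by Vilsmeier-type activation; chloride adds to C6 of the O-activated hydroxyquinone and the formamide leaves. The chromene olefin is conjugated to the quinone and should not add HCl.

Step 4
Reactants: 3 2,4-bis(allyloxy)-6-hydroxybenzaldehyde; 8 6-chloro-2,2-dimethyl-2H-chromene-5,8-dione
Product: 9 2,4-bis(allyloxy)-6-[(2,2-dimethyl-5,8-dioxo-5,8-dihydro-2H-chromen-6-yl)oxy]benzaldehyde
Conditions: K2CO3, DMF, 0 °C to rt, argon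
Reagents that add atoms: none
Why: Addition–elimination of a phenoxide on a haloquinone. The pyran oxygen turns C5=O into a vinylogous ester carbonyl, so C8=O is the more electrophilic carbonyl and C6, which is β to it, is the preferred site of conjugate attack; the chlorine therefore sits where the phenoxide adds anyway. The single free hydroxyl of 3 is the only nucleophile.

Step 5
Reactants: 9 2,4-bis(allyloxy)-6-[(2,2-dimethyl-5,8-dioxo-5,8-dihydro-2H-chromen-6-yl)oxy]benzaldehyde
Product: 10 2,4-bis(allyloxy)-6-[(2,2-dimethyl-5,8-dioxo-5,8-dihydro-2H-chromen-6-yl)oxy]benzoic acid
Conditions: NaClO2, NaH2PO4, 2-methyl-2-butene, t-BuOH/THF/H2O, 0 °C to rt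
Reagents that add atoms: sodium chlorite, [Na+].[O-]Cl=O
Why: Pinnick oxidation; chlorous acid converts the hindered aldehyde into the acid at about pH 4, and the excess of 2-methyl-2-butene traps HOCl before it reaches the allyl or chromene olefins or ring A. The quinone is already at its highest oxidation level and the aryloxyquinone is stable in weak acid.

Step 6
Reactants: 10 2,4-bis(allyloxy)-6-[(2,2-dimethyl-5,8-dioxo-5,8-dihydro-2H-chromen-6-yl)oxy]benzoic acid
Product: 12 1,3-bis(allyloxy)-7-hydroxypyranodepsidone, via hydroquinone acid 11 (not isolated)
Conditions: Na2S2O4, THF/H2O, rt; then EDC·HCl, DMAP, CH2Cl2 (high dilution), rt, argon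
Reagents that add atoms: none
Why: Dithionite reduction of the quinone followed by carbodiimide (Steglich-type) lactonization of the hydroxy acid. Of the two hydroquinone hydroxyls only the one next to the aryloxy carbon can reach the activated carboxyl group (seven-membered ring), and the other becomes the C7 phenol. High dilution and exclusion of air should suppress intermolecular acylation and reoxidation.

Step 7
Reactants: 12 1,3-bis(allyloxy)-7-hydroxypyranodepsidone
Product: 13 1,3-bis(allyloxy)-7-(tert-butyldimethylsilyloxy)pyranodepsidone
Conditions: TBSCl, imidazole, DMF, 0 °C to rt
Reagents that add atoms: tert-butyldimethylsilyl chloride, CC(C)(C)[Si](C)(C)Cl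
Why: Silylation of the only free phenol. The silyl ether is inert in the thermal step, cannot migrate to carbon as an allyl group would, and leaves with fluoride at the end without acid.

Step 8
Reactants: 13 1,3-bis(allyloxy)-7-(tert-butyldimethylsilyloxy)pyranodepsidone
Product: 15 2,4-diallyl-1,3-dihydroxy-7-(tert-butyldimethylsilyloxy)pyranodepsidone, via monoallyl phenol 14 (not isolated)
Conditions: PhNEt2 (degassed), 195 °C, sealed tube
Reagents that add atoms: none
Why: Twofold aromatic Claisen rearrangement, the thermal reaction of resorcinol bis(allyl ethers) being the closest known case. Each allyl aryl ether passes through a concerted, suprafacial [3,3] shift with a chair-like six-membered transition state to an ortho-cyclohexadienone that tautomerizes to the phenol. The allyl group on O1 can reach only C2, since its other ortho carbon C11a carries the lactone carbonyl, whereas the group on O3 can reach C2 or C4. If both groups arrive at C2, the blocked dienone cannot enolize and hands one allyl group on by a Cope [3,3] shift to C4, the carbon para to O1. Because the migrating group is unsubstituted allyl, one inversion and two inversions give the same CH2CH=CH2 substituent, so every pathway should end at 15; 14 is the intermediate of the pathway that starts at O1. No ring closes and no stereocentre is formed. The selectivity needed is ring A over ring B: ring B holds no allyl ether because O7 is silylated, and its free carbon C6 is neither ortho nor para to a migrating oxygen. The amine solvent keeps the medium free of acid, which should prevent cyclization of the ortho-allyl phenols to dihydrobenzofurans and protonation of the chromene, and 2,2-dimethylchromenes and aryl silyl ethers are known to tolerate this temperature range.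

Step 9
Reactants: 15 2,4-diallyl-1,3-dihydroxy-7-(tert-butyldimethylsilyloxy)pyranodepsidone
Product: 16 1,3-dihydroxy-2,4-bis(3-methylbut-2-enyl)-7-(tert-butyldimethylsilyloxy)pyranodepsidone
Conditions: 2-methyl-2-butene (large excess), second-generation Grubbs catalyst (H2IMes)(PCy3)Cl2Ru=CHPh (10 mol %), CH2Cl2, 40 °C, sealed tube
Reagents that add atoms: 2-methyl-2-butene, CC=C(C)C
Why: Olefin cross-metathesis of two terminal allyl groups with a trisubstituted olefin used in excess; the ruthenium alkylidene engages the monosubstituted olefins and delivers the isopropylidene ends. The chromene olefin is cyclic, conjugated and next to a quaternary carbon and should stay out, and free ortho-phenols are tolerated in this reaction type.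

Step 10
Reactants: 16 1,3-dihydroxy-2,4-bis(3-methylbut-2-enyl)-7-(tert-butyldimethylsilyloxy)pyranodepsidone
Product: 17 garcinisidone E (1,3,7-trihydroxy-2,4-bis(3-methylbut-2-enyl)pyranodepsidone)
Conditions: Bu4NF, AcOH, THF, 0 °C
Reagents that add atoms: none
Why: Fluoride cleavage of an aryl silyl ether; acetic acid buffers the phenoxide so that the aryl ester is not opened. No acid strong enough to close the ortho-prenyl phenols to chromans is present.

## Compound list

1 | 2,4,6-trihydroxybenzaldehyde | O=Cc1c(O)cc(O)cc1O | starting material
2 | allyl bromide | C=CCBr | starting material
3 | 2,4-bis(allyloxy)-6-hydroxybenzaldehyde | O=Cc1c(O)cc(OCC=C)cc1OCC=C | intermediate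
4 | 2,5-dihydroxy-1,4-benzoquinone | O=C1C=C(O)C(=O)C=C1O | starting material
5 | 3-methylbut-2-enal | CC(C)=CC=O | starting material
6 | Knoevenagel oxatriene, 5-hydroxy-3-(3-methylbut-2-enylidene)cyclohex-5-ene-1,2,4-trione (either geometry of the exocyclic olefin closes) | O=C1C=C(O)C(=O)C(=CC=C(C)C)C1=O | intermediate (not isolated)
7 | 6-hydroxy-2,2-dimethyl-2H-chromene-5,8-dione | O=C1C=C(O)C(=O)C2=C1OC(C)(C)C=C2 | intermediate
8 | 6-chloro-2,2-dimethyl-2H-chromene-5,8-dione | O=C1C=C(Cl)C(=O)C2=C1OC(C)(C)C=C2 | intermediate
9 | 2,4-bis(allyloxy)-6-[(2,2-dimethyl-5,8-dioxo-5,8-dihydro-2H-chromen-6-yl)oxy]benzaldehyde | O=Cc1c(OCC=C)cc(OCC=C)cc1OC1=CC(=O)C2=C(C=CC(C)(C)O2)C1=O | intermediate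
10 | 2,4-bis(allyloxy)-6-[(2,2-dimethyl-5,8-dioxo-5,8-dihydro-2H-chromen-6-yl)oxy]benzoic acid | OC(=O)c1c(OCC=C)cc(OCC=C)cc1OC1=CC(=O)C2=C(C=CC(C)(C)O2)C1=O | intermediate
11 | hydroquinone acid, 2,4-bis(allyloxy)-6-[(5,8-dihydroxy-2,2-dimethyl-2H-chromen-6-yl)oxy]benzoic acid | OC(=O)c1c(OCC=C)cc(OCC=C)cc1Oc1cc(O)c2OC(C)(C)C=Cc2c1O | intermediate (not isolated)
12 | 1,3-bis(allyloxy)-7-hydroxypyranodepsidone | C=CCOc1cc(OCC=C)c2c(c1)Oc1cc(O)c3OC(C)(C)C=Cc3c1OC2=O | intermediate
13 | 1,3-bis(allyloxy)-7-(tert-butyldimethylsilyloxy)pyranodepsidone | C=CCOc1cc(OCC=C)c2c(c1)Oc1cc(O[Si](C)(C)C(C)(C)C)c3OC(C)(C)C=Cc3c1OC2=O | intermediate (precursor of the key step)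
14 | monoallyl phenol, 2-allyl-3-allyloxy-1-hydroxy-7-(tert-butyldimethylsilyloxy)pyranodepsidone | C=CCOc1cc2c(c(O)c1CC=C)C(=O)Oc1c(cc(O[Si](C)(C)C(C)(C)C)c3c1C=CC(C)(C)O3)O2 | intermediate (not isolated)
15 | 2,4-diallyl-1,3-dihydroxy-7-(tert-butyldimethylsilyloxy)pyranodepsidone | C=CCc1c(O)c(CC=C)c2c(c1O)C(=O)Oc1c(cc(O[Si](C)(C)C(C)(C)C)c3c1C=CC(C)(C)O3)O2 | intermediate (product of the key step)
16 | 1,3-dihydroxy-2,4-bis(3-methylbut-2-enyl)-7-(tert-butyldimethylsilyloxy)pyranodepsidone | CC(C)=CCc1c(O)c(CC=C(C)C)c2c(c1O)C(=O)Oc1c(cc(O[Si](C)(C)C(C)(C)C)c3c1C=CC(C)(C)O3)O2 | intermediate
17 | garcinisidone E (no stereocentre) | CC(C)=CCc1c(O)c(CC=C(C)C)c2c(c1O)C(=O)Oc1c(cc(O)c3c1C=CC(C)(C)O3)O2 | target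

## Step count and least certain steps

Total step count: 10. Longest linear sequence: 9 steps (4 to 17, steps 2 to 10); the ring A branch (1 to 3, step 1) joins at step 4.

**Step 8 (key step).** The most likely failure is incomplete relay, in which the second migration stalls at a monoallyl phenol or at the doubly allylated dienone. Thermal loss of material through cyclization of the ortho-allyl phenols onto their olefins or through loss of the silyl group is also possible. The fallback replaces the pericyclic transfer by halogenation and cross-coupling; it sets out from 13 and returns at 15. The two allyl ethers of 13 would be removed with the zerovalent palladium complex Pd(PPh3)4 and morpholine to give 1,3-dihydroxy-7-(tert-butyldimethylsilyloxy)pyranodepsidone F1. N-Bromosuccinimide at low temperature should brominate the resorcinol-type ring A at its two free carbons, giving 2,4-dibromo-1,3-dihydroxy-7-(tert-butyldimethylsilyloxy)pyranodepsidone F2. A twofold Stille coupling with allyltributylstannane (Pd(PPh3)4, DMF, 90 °C) would then give 15.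

**Step 5.** What may go wrong is oxidative damage beside the aldehyde: chlorination of the electron-rich ring A if HOCl is not trapped fast enough, or nucleophilic attack of chlorite on the quinone with loss of the aryloxy group. The fallback brings the carboxyl group in at the right oxidation level, so no oxidation is needed; it sets out from 2 and 8 and returns at 10. Commercial methyl 2,4,6-trihydroxybenzoate F3 would be bis-allylated with 2 and K2CO3 to methyl 2,4-bis(allyloxy)-6-hydroxybenzoate F4 and saponified (KOH, aqueous ethanol, reflux; acidified cold) to 2,4-bis(allyloxy)-6-hydroxybenzoic acid F5. The dianion of F5 (K2CO3, DMF) would be coupled with 8, the phenoxide being the better nucleophile of the two anionic sites, to give 10 directly.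

**Step 6.** The risks are reoxidation of the hydroquinone during handling, intermolecular acylation at the unhindered para hydroxyl leading to oligomers, and slow acyl transfer between two hindered partners with rearrangement of the activated acid to an N-acylurea. The fallback protects first and closes second with a different acyl activation; it sets out from 10 (through 11) and returns at 13, leaving out step 7. After the dithionite reduction, 11 would be treated with TBSCl and imidazole, which should silylate the carboxyl group and the less hindered C8 hydroxyl of the chromene to give tert-butyldimethylsilyl 2,4-bis(allyloxy)-6-{[8-(tert-butyldimethylsilyloxy)-5-hydroxy-2,2-dimethyl-2H-chromen-6-yl]oxy}benzoate F6. Aqueous work-up (THF, water, AcOH) hydrolyses the silyl ester to 2,4-bis(allyloxy)-6-{[8-(tert-butyldimethylsilyloxy)-5-hydroxy-2,2-dimethyl-2H-chromen-6-yl]oxy}benzoic acid F7, in which only the hydroxyl needed for ring closure is free. Mukaiyama lactonization (2-chloro-1-methylpyridinium iodide, Et3N, CH2Cl2, high dilution) would then give 13.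

**Step 2.** What may go wrong is over-reaction: the product still holds an enolic CH and can take up a second molecule of 5, and the poorly soluble quinone may react sluggishly while 5 self-condenses. The fallback desymmetrizes the quinone before the annulation; it sets out from 4 and returns at 7. Compound 4 would be converted with methanol and acid into 2,5-dimethoxy-1,4-benzoquinone F8, and one methoxy group would be hydrolysed with one equivalent of aqueous NaOH to give 2-hydroxy-5-methoxy-1,4-benzoquinone F9. F9 has a single enolic CH, so the annulation with 5 can occur only once. The pyran closure is reversible, so the more stable para-quinone, 6-methoxy-2,2-dimethyl-2H-chromene-5,8-dione F10, should result, and its vinylogous ester would be saponified with aqueous LiOH to 7.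

## Further compounds

F1 | step 8 | 1,3-dihydroxy-7-(tert-butyldimethylsilyloxy)pyranodepsidone | Oc1cc(O)c2c(c1)Oc1cc(O[Si](C)(C)C(C)(C)C)c3OC(C)(C)C=Cc3c1OC2=O
F2 | step 8 | 2,4-dibromo-1,3-dihydroxy-7-(tert-butyldimethylsilyloxy)pyranodepsidone | Oc1c(Br)c(O)c2c(c1Br)Oc1cc(O[Si](C)(C)C(C)(C)C)c3OC(C)(C)C=Cc3c1OC2=O
F3 | step 5 | methyl 2,4,6-trihydroxybenzoate (commercial) | COC(=O)c1c(O)cc(O)cc1O
F4 | step 5 | methyl 2,4-bis(allyloxy)-6-hydroxybenzoate | COC(=O)c1c(O)cc(OCC=C)cc1OCC=C
F5 | step 5 | 2,4-bis(allyloxy)-6-hydroxybenzoic acid | OC(=O)c1c(O)cc(OCC=C)cc1OCC=C
F6 | step 6 | tert-butyldimethylsilyl 2,4-bis(allyloxy)-6-{[8-(tert-butyldimethylsilyloxy)-5-hydroxy-2,2-dimethyl-2H-chromen-6-yl]oxy}benzoate | CC(C)(C)[Si](C)(C)OC(=O)c1c(OCC=C)cc(OCC=C)cc1Oc1cc(O[Si](C)(C)C(C)(C)C)c2OC(C)(C)C=Cc2c1O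
F7 | step 6 | 2,4-bis(allyloxy)-6-{[8-(tert-butyldimethylsilyloxy)-5-hydroxy-2,2-dimethyl-2H-chromen-6-yl]oxy}benzoic acid | OC(=O)c1c(OCC=C)cc(OCC=C)cc1Oc1cc(O[Si](C)(C)C(C)(C)C)c2OC(C)(C)C=Cc2c1O
F8 | step 2 | 2,5-dimethoxy-1,4-benzoquinone | COC1=CC(=O)C(OC)=CC1=O
F9 | step 2 | 2-hydroxy-5-methoxy-1,4-benzoquinone | COC1=CC(=O)C(O)=CC1=O
F10 | step 2 | 6-methoxy-2,2-dimethyl-2H-chromene-5,8-dione | COC1=CC(=O)C2=C(C=CC(C)(C)O2)C1=O
A1 | alternative 1 | 6-hydroxy-2,2-dimethyl-2H-chromene-5,8-dione | O=C1C=C(O)C(=O)C2=C1OC(C)(C)C=C2
A2 | alternative 1 | methyl 2,4,6-trihydroxy-3,5-bis(3-methylbut-2-enyl)benzoate | COC(=O)c1c(O)c(CC=C(C)C)c(O)c(CC=C(C)C)c1O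
A3 | alternative 2 | chroman-fused 1,3-diacetoxy-7-benzyloxy depsidone (2,2-dimethyldihydropyran on C8/C9) | CC(=O)Oc1cc(OC(C)=O)c2c(c1)Oc1cc(OCc4ccccc4)c3c(c1OC2=O)CCC(C)(C)O3
A4 | alternative 2 | chroman-fused diacetoxy benzyloxy xanthone (ketone in place of the ester of A3) | CC(=O)Oc1cc(OC(C)=O)c2c(c1)Oc1cc(OCc4ccccc4)c3c(c1C2=O)CCC(C)(C)O3
A5 | alternative 3 | methyl 2-{[5,8-bis(methoxymethoxy)-2,2-dimethyl-2H-chromen-6-yl]oxy}-4,6-dihydroxy-3,5-bis(3-methylbut-2-enyl)benzoate | COC(=O)c1c(O)c(CC=C(C)C)c(O)c(CC=C(C)C)c1Oc1cc(OCOC)c2OC(C)(C)C=Cc2c1OCOC
A6 | alternative 3 | 1-methoxy-2,4-bis(3-methylbut-2-enyl)-1,3-bis(trimethylsilyloxy)buta-1,3-diene | COC(O[Si](C)(C)C)=C(CC=C(C)C)C(O[Si](C)(C)C)=CCC=C(C)C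
A7 | alternative 3 | methyl 3-{[5,8-bis(methoxymethoxy)-2,2-dimethyl-2H-chromen-6-yl]oxy}propiolate | COC(=O)C#COc1cc(OCOC)c2OC(C)(C)C=Cc2c1OCOC
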